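Its constants come from no measurement; no experiment stands behind them.

Turn the question round and ask what has to be true of this flask for any of the three changes to pay.

    gas phase ⇌ dissolved gas, rate k1*(csat - [dissolved gas]) (k1 = 0.44 s⁻¹, csat = 11 mM)
    substrate + dissolved gas + free catalyst → free catalyst + target (k2 = 13000 M⁻² s⁻¹)
    free catalyst → spent catalyst A (k3 = 0.0016 s⁻¹)
    2 free catalyst → spent catalyst B (k4 = 1.2 M⁻¹ s⁻¹)
    target ⇌ isomer of the product (K5 = 1.2, k5 = 0.0026 s⁻¹)

substrate 0.050 M; gas phase 11 mM (held); free catalyst 0.50 mM; time 2.0 h

- how much target there is at 2.0 h, in percent of the substrate charged
- the change that raises the amount of target at 2.0 h, in percent of the substrate charged most ("none" if none brings more than 2 percentage points) (Sunday's / Thursday's / Friday's / none)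
- amount of target at 2.0 h, in percent of the substrate charged, after Thursday's

- Sunday's: doubling the amount of free catalyst, all else as stated
- Thursday's: doubling the saturation concentration of gas phase, all else as stated
- Friday's: doubling the transfer coefficient of step 1, all else as stated

- a doubled species enters its step squared and goes two at a time
- at the start none of the gas is dissolved
- run time (flask): 2.0 h

A change can add more than 2 percentage points of target at 2.0 h on condition that target then stands that far short of where it can go. Target and isomer of the product relax with a half-life of 2.42 min, short against 2.0 h, so in this flask, by 2.0 h, target holds a fraction 0.455 of whatever substrate has reacted. The opposite outcome therefore needs substrate left at the end.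

How much is left is my own reckoning. With substrate and free catalyst at their charges, gas transfer at 0.44 s⁻¹ stands against a demand of 0.325 s⁻¹, so, once the empty solution has filled, I put dissolved gas near a fraction 0.575 of saturation, climbing as substrate falls. Substrate falls in a pseudo-first-order way, its rate coefficient being the constant of the step times dissolved gas times free catalyst. Hold the gas at that level and integrate the free catalyst through both of its losses, and you get the reach, 19.2: the natural-log units of substrate the charged catalyst can remove at that gas level before it is lost. The fraction of substrate left is then about 4.69 × 10⁻⁹. In this reckoning target falls short by more than 2 points when the reach is under 3.12, and this flask stands above that. I commit to a fraction 0.455 of the charge as target, with no change worth taking.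

The forecast gives 45.5% (range 44.5% to 46.5%), none as the best change, and 45.5% (range 44.5% to 46.5%) after Thursday's: “The substrate is used up within a few minutes, long before the catalyst dies”.

The flask gives 45.5%, best change none, and 45.5% after Thursday's. It already holds 45.5% target at 0.500 h. Thursday's lifts the reach to 38.4, further above 3.12, and gains 0 points.

The neighbour flask charged with 0.0013 M free catalyst has a reach of 22.1, also above 3.12, which points to a fraction 0.455 as target. The simulation of that neighbour gives 45.5% target with 0% of its substrate left.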